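**Plan**
- Retrosynthesis: after removal of three MOM ethers, ring C is cut at C4–C4a (aryl–carbonyl), O1–C8a and O1–C2. Ring A becomes a 3,5-dialkoxy-4-prenylbenzyne (C4a≡C8a) and the rest a 2-arylacrylic acid carrying ring B with its geranyl chain.
- Enabling feature: ring A is an ortho-acyl aryl ether in which the acyl-bearing carbon C4a is flanked by the C5 oxygen. An aryne with an alkoxy group beside the triple bond takes an O-nucleophile at the remote carbon (C8a) and passes the acyl carbon to C4a, so one carboxylate delivers O1 and C4 to neighbouring ring carbons; the acrylate CH2 becomes C2.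
- Forward order: ring A fragment (resorcinol, prenylation between two MOM ethers, C–H borylation/oxidation, ortho-silylaryl triflate 14); ring B fragment (bromophenylacetate, allyl–aryl coupling with geranyl bromide, α-methylenation, acid 22); ring C arises last, in the step that joins the fragments.
- Helpers: the silyl/triflate pair is expelled in the key step; the MOM groups come off in the last step.
- Stereochemistry: C3 is configurationally labile and is left racemic until ring C exists. Noyori asymmetric transfer hydrogenation with dynamic kinetic resolution then sets C3 (R) together with C4, and Dess–Martin oxidation returns the ketone. The E-alkene comes from geranyl bromide.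

Key step: step 12

Remark: chroman-4-one numbering is used (O1, C2, C3, C4, C4a, C5–C8, C8a); compounds drawn without stereodescriptors at C3 are racemates.

Step 1
Reactants: 1 resorcinol
Product: 2 1,3-bis(methoxymethoxy)benzene
Conditions: NaH, MOMCl, DMF, 0 °C to rt
Reagents that add atoms: chloromethyl methyl ether, COCCl
Why: Double Williamson etherification of the resorcinol dianion installs the two MOM groups that later direct metalation and protect the C5 and C7 oxygens.

Step 2
Reactants: 2 1,3-bis(methoxymethoxy)benzene; 3 1-bromo-3-methylbut-2-ene (prenyl bromide)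
Product: 5 1,3-bis(methoxymethoxy)-2-(3-methylbut-2-en-1-yl)benzene, via aryllithium 4 (not isolated)
Conditions: n-BuLi, THF, 0 °C; then CuI (10 mol%), 3, −78 °C to rt
Reagents that add atoms: n-butyllithium, [Li]CCCC (lithium of 4 only)
Why: Directed ortho-metalation takes the carbon flanked by both MOM ethers, and copper-assisted SN2 allylation of the aryllithium with prenyl bromide should give the linear prenyl arene.

Step 3
Reactants: 5 1,3-bis(methoxymethoxy)-2-(3-methylbut-2-en-1-yl)benzene
Product: 7 3,5-bis(methoxymethoxy)-4-(3-methylbut-2-en-1-yl)phenol, via arylboronate 6 (not isolated)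
Conditions: [Ir(OMe)(cod)]2 (1.5 mol%), 4,4'-di-tert-butyl-2,2'-bipyridine, B2pin2, THF, 70 °C; then H2O2, NaOH (aq), 0 °C
Reagents that add atoms: bis(pinacolato)diboron, CC1(C)OB(OC1(C)C)B1OC(C)(C)C(C)(C)O1 (boryl group of 6 only); hydrogen peroxide, OO (phenol oxygen of 7)
Why: Sterically controlled iridium-catalysed C–H borylation should take the only ring C–H without an ortho substituent (para to the prenyl group, trisubstituted alkene inert), and oxidation of the C–B bond by boron-to-oxygen aryl shift gives the phenol.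

Step 4
Reactants: 7 3,5-bis(methoxymethoxy)-4-(3-methylbut-2-en-1-yl)phenol
Product: 8 3,5-bis(methoxymethoxy)-4-(3-methylbut-2-en-1-yl)phenyl N-isopropylcarbamate
Conditions: i-PrNCO, Et3N (cat.), CH2Cl2, rt
Reagents that add atoms: isopropyl isocyanate, CC(C)N=C=O
Why: Base-catalysed addition of the phenol to the isocyanate (carbamoylation) installs a strong ortho-directing group that is easily removed later.

Step 5
Reactants: 8 3,5-bis(methoxymethoxy)-4-(3-methylbut-2-en-1-yl)phenyl N-isopropylcarbamate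
Product: 12 3,5-bis(methoxymethoxy)-4-(3-methylbut-2-en-1-yl)-2-(trimethylsilyl)phenyl N-isopropylcarbamate, via N-silyl carbamate 9 (not isolated), via aryllithium 10 (not isolated), via disilyl carbamate 11 (not isolated)
Conditions: TBSOTf, TMEDA, Et2O, 0 °C to rt; then n-BuLi, TMEDA, −78 °C; then TMSCl, −78 °C to rt; aq. NH4Cl
Reagents that add atoms: tert-butyldimethylsilyl triflate, CC(C)(C)[Si](C)(C)OS(=O)(=O)C(F)(F)F (N-silyl group of 9–11 only); n-butyllithium, [Li]CCCC (lithium of 10 only); chlorotrimethylsilane, C[Si](C)(C)Cl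
Why: After temporary N-silylation the carbamate and the neighbouring MOM ether together direct ortho-lithiation (directed ortho-metalation) to one of the two equivalent ring positions, TMSCl quenches the aryllithium, and aqueous work-up removes the N-silyl group.

Step 6
Reactants: 12 3,5-bis(methoxymethoxy)-4-(3-methylbut-2-en-1-yl)-2-(trimethylsilyl)phenyl N-isopropylcarbamate
Product: 14 3,5-bis(methoxymethoxy)-4-(3-methylbut-2-en-1-yl)-2-(trimethylsilyl)phenyl trifluoromethanesulfonate, via silylphenol 13 (not isolated)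
Conditions: DBU, Et2NH, MeCN, 40 °C; then PhNTf2, rt
Reagents that add atoms: N-phenylbis(trifluoromethanesulfonimide), O=S(=O)(N(c1ccccc1)S(=O)(=O)C(F)(F)F)C(F)(F)F
Why: DBU induces E1cB loss of isopropyl isocyanate (trapped by Et2NH as a urea) and the freed phenoxide is triflated in the same flask, completing the ortho-silylaryl triflate with silicon between the triflate and a MOM ether.

Step 7
Reactants: 15 methyl 2-(3-bromo-4-hydroxyphenyl)acetate
Product: 16 methyl 2-[3-bromo-4-(methoxymethoxy)phenyl]acetate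
Conditions: MOMCl, K2CO3, acetone, 0 °C to rt
Reagents that add atoms: chloromethyl methyl ether, COCCl
Why: Williamson etherification of the phenoxide under conditions too mild to enolise the ester protects the ring B phenol.

Step 8
Reactants: 16 methyl 2-[3-bromo-4-(methoxymethoxy)phenyl]acetate
Product: 17 methyl 2-[4-(methoxymethoxy)-3-(4,4,5,5-tetramethyl-1,3,2-dioxaborolan-2-yl)phenyl]acetate
Conditions: PdCl2(dppf) (3 mol%), B2pin2, KOAc, 1,4-dioxane, 85 °C
Reagents that add atoms: bis(pinacolato)diboron, CC1(C)OB(OC1(C)C)B1OC(C)(C)C(C)(C)O1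
Why: Miyaura borylation of the aryl bromide tolerates the ester and turns ring B into the nucleophile for the allylation.

Step 9
Reactants: 17 methyl 2-[4-(methoxymethoxy)-3-(4,4,5,5-tetramethyl-1,3,2-dioxaborolan-2-yl)phenyl]acetate; 18 (2E)-1-bromo-3,7-dimethylocta-2,6-diene (geranyl bromide)
Product: 19 methyl 2-{3-[(2E)-3,7-dimethylocta-2,6-dien-1-yl]-4-(methoxymethoxy)phenyl}acetate
Conditions: Pd(PPh3)4 (5 mol%), CsF, THF, 60 °C
Reagents that add atoms: none
Why: Suzuki–Miyaura allyl–aryl coupling in which the π-geranylpalladium bromide accepts the aryl group from boron and reductive elimination at the less hindered allyl terminus should give the linear product with the E alkene retained.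

Step 10
Reactants: 19 methyl 2-{3-[(2E)-3,7-dimethylocta-2,6-dien-1-yl]-4-(methoxymethoxy)phenyl}acetate
Product: 21 methyl 2-{3-[(2E)-3,7-dimethylocta-2,6-dien-1-yl]-4-(methoxymethoxy)phenyl}prop-2-enoate, via hydroxymethyl ester 20 (not isolated)
Conditions: paraformaldehyde, K2CO3, n-Bu4NI (cat.), toluene, 80 °C
Reagents that add atoms: formaldehyde (as paraformaldehyde), C=O
Why: Aldol addition of the arylacetate enolate to formaldehyde and E1cB dehydration (α-methylenation) give the 2-arylacrylate whose CH2 becomes C2 of the target.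

Step 11
Reactants: 21 methyl 2-{3-[(2E)-3,7-dimethylocta-2,6-dien-1-yl]-4-(methoxymethoxy)phenyl}prop-2-enoate
Product: 22 2-{3-[(2E)-3,7-dimethylocta-2,6-dien-1-yl]-4-(methoxymethoxy)phenyl}prop-2-enoic acid
Conditions: LiOH, THF/H2O, 0 °C to rt; then 1 M HCl to pH 4, 0 °C
Reagents that add atoms: lithium hydroxide, [Li+].[OH-]
Why: Saponification of the methyl ester at low temperature with careful acidification should give the acrylic acid without loss of the MOM ether.

Step 12
Reactants: 14 3,5-bis(methoxymethoxy)-4-(3-methylbut-2-en-1-yl)-2-(trimethylsilyl)phenyl trifluoromethanesulfonate; 22 2-{3-[(2E)-3,7-dimethylocta-2,6-dien-1-yl]-4-(methoxymethoxy)phenyl}prop-2-enoic acid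
Product: 25 rac-3-{3-[(2E)-3,7-dimethylocta-2,6-dien-1-yl]-4-(methoxymethoxy)phenyl}-5,7-bis(methoxymethoxy)-6-(3-methylbut-2-en-1-yl)chroman-4-one, via aryne 23 (not isolated), via hydroxyaryl vinyl ketone 24 (not isolated)
Conditions: CsF (4 equiv), 22 (1.3 equiv), THF, 125 °C, sealed tube
Reagents that add atoms: none
Why: Fluoride removes the silyl group of 14 to release aryne 23, and the caesium carboxylate of 22 attacks C8a, the aryne carbon remote from the C5 methoxymethoxy group, because that inductively withdrawing oxygen distorts the triple bond and stabilises the carbanion developing next to it at C4a. The C4a carbanion closes on the ester carbonyl (4-exo-trig, a benzoxete alkoxide) and so forges the C4–C4a bond, the four-membered ring opens by C–O cleavage to the ortho-acylphenoxide 24, and this phenoxide closes ring C by 6-endo-trig oxa-Michael addition to the α-aryl enone. The closest known reaction type is the aryne insertion into the C–O bond of α,β-unsaturated carboxylic acids that gives chroman-4-ones (aryne acyl transfer followed by Michael ring closure). C3 arises by uncontrolled protonation of the enolate, so 25 is racemic by design and the centre is set in step 13. The step needs regioselective addition to the aryne and carbonyl attack in preference to protonation of the aryl anion: the C5 oxygen beside the triple bond secures the first, and heating in THF, which offers no acidic hydrogen, favours the second.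

Step 13
Reactants: 25 rac-3-{3-[(2E)-3,7-dimethylocta-2,6-dien-1-yl]-4-(methoxymethoxy)phenyl}-5,7-bis(methoxymethoxy)-6-(3-methylbut-2-en-1-yl)chroman-4-one
Product: 26 (3R,4R)-3-{3-[(2E)-3,7-dimethylocta-2,6-dien-1-yl]-4-(methoxymethoxy)phenyl}-5,7-bis(methoxymethoxy)-6-(3-methylbut-2-en-1-yl)chroman-4-ol
Conditions: RuCl(p-cymene)[(R,R)-TsDPEN] (5 mol%), HCO2H (5 equiv), Et3N (10 equiv), EtOAc, 40 °C
Reagents that add atoms: none
Why: Noyori asymmetric transfer hydrogenation with dynamic kinetic resolution, in which Et3N keeps C3 racemising through the enol while the (R,R)-catalyst should deliver hydride to the C4 face that gives the 4R carbinol (aryl ketone model) and reduce fastest the enantiomer that takes hydride anti to the C3 aryl group, giving the cis-(3R,4R) alcohol.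

Step 14
Reactants: 26 (3R,4R)-3-{3-[(2E)-3,7-dimethylocta-2,6-dien-1-yl]-4-(methoxymethoxy)phenyl}-5,7-bis(methoxymethoxy)-6-(3-methylbut-2-en-1-yl)chroman-4-ol
Product: 27 (3R)-3-{3-[(2E)-3,7-dimethylocta-2,6-dien-1-yl]-4-(methoxymethoxy)phenyl}-5,7-bis(methoxymethoxy)-6-(3-methylbut-2-en-1-yl)chroman-4-one
Conditions: Dess–Martin periodinane, CH2Cl2, 0 °C to rt
Reagents that add atoms: none
Why: Dess–Martin oxidation of the benzylic alcohol under non-basic conditions should return the C4 ketone without enolisation, so C3 keeps the R configuration while the C4 centre is erased.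

Step 15
Reactants: 27 (3R)-3-{3-[(2E)-3,7-dimethylocta-2,6-dien-1-yl]-4-(methoxymethoxy)phenyl}-5,7-bis(methoxymethoxy)-6-(3-methylbut-2-en-1-yl)chroman-4-one
Product: 28 (3R)-3-{3-[(2E)-3,7-dimethylocta-2,6-dien-1-yl]-4-hydroxyphenyl}-5,7-dihydroxy-6-(3-methylbut-2-en-1-yl)chroman-4-one
Conditions: ZnBr2, n-PrSH, CH2Cl2, 0 °C, short reaction time
Reagents that add atoms: none
Why: Lewis acid-assisted cleavage of the three aryl MOM ethers with thiol capture of the methoxymethyl unit is aprotic, cold and brief, so the C3–H next to the ketone should not enolise and the prenyl and geranyl alkenes should not cyclise onto the neighbouring phenols.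

**Compound list**
1 | resorcinol | Oc1cccc(O)c1 | starting material
2 | 1,3-bis(methoxymethoxy)benzene | COCOc1cccc(OCOC)c1 | intermediate
3 | 1-bromo-3-methylbut-2-ene (prenyl bromide) | CC(C)=CCBr | starting material
4 | [2,6-bis(methoxymethoxy)phenyl]lithium | [Li]c1c(OCOC)cccc1OCOC | intermediate
5 | 1,3-bis(methoxymethoxy)-2-(3-methylbut-2-en-1-yl)benzene | COCOc1cccc(OCOC)c1CC=C(C)C | intermediate
6 | 2-[3,5-bis(methoxymethoxy)-4-(3-methylbut-2-en-1-yl)phenyl]-4,4,5,5-tetramethyl-1,3,2-dioxaborolane | COCOc1cc(B2OC(C)(C)C(C)(C)O2)cc(OCOC)c1CC=C(C)C | intermediate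
7 | 3,5-bis(methoxymethoxy)-4-(3-methylbut-2-en-1-yl)phenol | COCOc1cc(O)cc(OCOC)c1CC=C(C)C | intermediate
8 | 3,5-bis(methoxymethoxy)-4-(3-methylbut-2-en-1-yl)phenyl N-isopropylcarbamate | COCOc1cc(OC(=O)NC(C)C)cc(OCOC)c1CC=C(C)C | intermediate
9 | 3,5-bis(methoxymethoxy)-4-(3-methylbut-2-en-1-yl)phenyl N-(tert-butyldimethylsilyl)-N-isopropylcarbamate | COCOc1cc(OC(=O)N(C(C)C)[Si](C)(C)C(C)(C)C)cc(OCOC)c1CC=C(C)C | intermediate
10 | 2-lithio derivative of 9 | COCOc1cc(OC(=O)N(C(C)C)[Si](C)(C)C(C)(C)C)c([Li])c(OCOC)c1CC=C(C)C | intermediate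
11 | 3,5-bis(methoxymethoxy)-4-(3-methylbut-2-en-1-yl)-2-(trimethylsilyl)phenyl N-(tert-butyldimethylsilyl)-N-isopropylcarbamate | COCOc1cc(OC(=O)N(C(C)C)[Si](C)(C)C(C)(C)C)c([Si](C)(C)C)c(OCOC)c1CC=C(C)C | intermediate
12 | 3,5-bis(methoxymethoxy)-4-(3-methylbut-2-en-1-yl)-2-(trimethylsilyl)phenyl N-isopropylcarbamate | COCOc1cc(OC(=O)NC(C)C)c([Si](C)(C)C)c(OCOC)c1CC=C(C)C | intermediate
13 | 3,5-bis(methoxymethoxy)-4-(3-methylbut-2-en-1-yl)-2-(trimethylsilyl)phenol | COCOc1cc(O)c([Si](C)(C)C)c(OCOC)c1CC=C(C)C | intermediate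
14 | 3,5-bis(methoxymethoxy)-4-(3-methylbut-2-en-1-yl)-2-(trimethylsilyl)phenyl trifluoromethanesulfonate | COCOc1cc(OS(=O)(=O)C(F)(F)F)c([Si](C)(C)C)c(OCOC)c1CC=C(C)C | intermediate
15 | methyl 2-(3-bromo-4-hydroxyphenyl)acetate | COC(=O)Cc1ccc(O)c(Br)c1 | starting material
16 | methyl 2-[3-bromo-4-(methoxymethoxy)phenyl]acetate | COCOc1ccc(CC(=O)OC)cc1Br | intermediate
17 | methyl 2-[4-(methoxymethoxy)-3-(4,4,5,5-tetramethyl-1,3,2-dioxaborolan-2-yl)phenyl]acetate | COCOc1ccc(CC(=O)OC)cc1B1OC(C)(C)C(C)(C)O1 | intermediate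
18 | (2E)-1-bromo-3,7-dimethylocta-2,6-diene (geranyl bromide) | CC(C)=CCC/C(C)=C/CBr | starting material
19 | methyl 2-{3-[(2E)-3,7-dimethylocta-2,6-dien-1-yl]-4-(methoxymethoxy)phenyl}acetate | CC(C)=CCC/C(C)=C/Cc1cc(CC(=O)OC)ccc1OCOC | intermediate
20 | rac-methyl 2-{3-[(2E)-3,7-dimethylocta-2,6-dien-1-yl]-4-(methoxymethoxy)phenyl}-3-hydroxypropanoate | CC(C)=CCC/C(C)=C/Cc1cc(C(CO)C(=O)OC)ccc1OCOC | intermediate
21 | methyl 2-{3-[(2E)-3,7-dimethylocta-2,6-dien-1-yl]-4-(methoxymethoxy)phenyl}prop-2-enoate | CC(C)=CCC/C(C)=C/Cc1cc(C(=C)C(=O)OC)ccc1OCOC | intermediate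
22 | 2-{3-[(2E)-3,7-dimethylocta-2,6-dien-1-yl]-4-(methoxymethoxy)phenyl}prop-2-enoic acid | CC(C)=CCC/C(C)=C/Cc1cc(C(=C)C(=O)O)ccc1OCOC | intermediate
23 | 3,5-bis(methoxymethoxy)-4-(3-methylbut-2-en-1-yl)benzyne (1,2-didehydrobenzene) | COCOC1=CC#CC(OCOC)=C1CC=C(C)C | intermediate
24 | 2-{3-[(2E)-3,7-dimethylocta-2,6-dien-1-yl]-4-(methoxymethoxy)phenyl}-1-[6-hydroxy-2,4-bis(methoxymethoxy)-3-(3-methylbut-2-en-1-yl)phenyl]prop-2-en-1-one | CC(C)=CCC/C(C)=C/Cc1cc(C(=C)C(=O)c2c(O)cc(OCOC)c(CC=C(C)C)c2OCOC)ccc1OCOC | intermediate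
25 | rac-3-{3-[(2E)-3,7-dimethylocta-2,6-dien-1-yl]-4-(methoxymethoxy)phenyl}-5,7-bis(methoxymethoxy)-6-(3-methylbut-2-en-1-yl)chroman-4-one | CC(C)=CCC/C(C)=C/Cc1cc(C2COc3cc(OCOC)c(CC=C(C)C)c(OCOC)c3C2=O)ccc1OCOC | intermediate
26 | (3R,4R)-3-{3-[(2E)-3,7-dimethylocta-2,6-dien-1-yl]-4-(methoxymethoxy)phenyl}-5,7-bis(methoxymethoxy)-6-(3-methylbut-2-en-1-yl)chroman-4-ol | CC(C)=CCC/C(C)=C/Cc1cc([C@@H]2COc3cc(OCOC)c(CC=C(C)C)c(OCOC)c3[C@@H]2O)ccc1OCOC | intermediate
27 | (3R)-3-{3-[(2E)-3,7-dimethylocta-2,6-dien-1-yl]-4-(methoxymethoxy)phenyl}-5,7-bis(methoxymethoxy)-6-(3-methylbut-2-en-1-yl)chroman-4-one | CC(C)=CCC/C(C)=C/Cc1cc([C@@H]2COc3cc(OCOC)c(CC=C(C)C)c(OCOC)c3C2=O)ccc1OCOC | intermediate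
28 | (3R)-3-{3-[(2E)-3,7-dimethylocta-2,6-dien-1-yl]-4-hydroxyphenyl}-5,7-dihydroxy-6-(3-methylbut-2-en-1-yl)chroman-4-one | CC(C)=CCC/C(C)=C/Cc1cc([C@@H]2COc3cc(O)c(CC=C(C)C)c(O)c3C2=O)ccc1O | target

**Totals and risks**
Total step count: 15. Longest linear sequence: 10 steps (steps 1–6, then 12–15).

Steps most likely to fail:

1. Step 12. The aryl carbanion may be protonated before it reaches the carbonyl (the sequence then stops at the aryl ester), the 2-arylacrylate may self-add at 125 °C, the aryne may undergo ene reaction with the trisubstituted alkenes, and the product phenoxide or enolate may be arylated again. The fallback sets out from 7 (with 21) and returns at 25. Phenol 7 is added to acrylate 21 by base-catalysed oxa-Michael addition (Cs2CO3 cat., MeCN, rt) to give rac-methyl 3-[3,5-bis(methoxymethoxy)-4-(3-methylbut-2-en-1-yl)phenoxy]-2-{3-[(2E)-3,7-dimethylocta-2,6-dien-1-yl]-4-(methoxymethoxy)phenyl}propanoate F1. The ester is cleaved without strong base by Me3SnOH (1,2-dichloroethane, 70 °C) to the corresponding rac-propanoic acid F2. Trifluoroacetic anhydride (CH2Cl2, 0 °C) then closes ring C by intramolecular Friedel–Crafts acylation at either of the two equivalent positions ortho to the ether oxygen, which gives 25.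

2. Step 13. Hydride transfer to the hindered, electron-rich C4 ketone beside the C5 ether may be slow, racemisation of C3 may fail to outpace reduction (eroding enantiomeric and cis/trans selectivity), and base-induced opening of ring C may lead to reduction of the open enone. The fallback sets out from 25 and returns at 27. Preparative chromatography on a chiral stationary phase (supercritical CO2/2-propanol) separates 25 into 27 and its enantiomer, (3S)-3-{3-[(2E)-3,7-dimethylocta-2,6-dien-1-yl]-4-(methoxymethoxy)phenyl}-5,7-bis(methoxymethoxy)-6-(3-methylbut-2-en-1-yl)chroman-4-one F3. F3 is racemised back to 25 with catalytic DBU in toluene and recycled.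

3. Step 15. Acid-promoted enolisation at C3 may erode the enantiomeric purity, and the prenyl or geranyl alkene may add to a neighbouring phenol. The fallback sets out from 25 and returns at 28. The MOM ethers are removed at the racemic stage, where enolisation costs nothing (HCl, MeOH/THF, 40 °C), giving rac-3-{3-[(2E)-3,7-dimethylocta-2,6-dien-1-yl]-4-hydroxyphenyl}-5,7-dihydroxy-6-(3-methylbut-2-en-1-yl)chroman-4-one F4. TBSOTf/2,6-lutidine (CH2Cl2, 0 °C) gives the rac-tris(tert-butyldimethylsilyl) ether F5. The transfer hydrogenation of step 13 then gives the (3R,4R)-tris(tert-butyldimethylsilyloxy)chroman-4-ol F6, and Dess–Martin oxidation gives the (3R)-tris(tert-butyldimethylsilyloxy)chroman-4-one F7. Et3N·3HF (THF, 0 °C) removes the silyl ethers under buffered, non-enolising conditions to give 28.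

**Further compounds**
F1 | step 12 | rac-methyl 3-[3,5-bis(methoxymethoxy)-4-(3-methylbut-2-en-1-yl)phenoxy]-2-{3-[(2E)-3,7-dimethylocta-2,6-dien-1-yl]-4-(methoxymethoxy)phenyl}propanoate | CC(C)=CCC/C(C)=C/Cc1cc(C(COc2cc(OCOC)c(CC=C(C)C)c(OCOC)c2)C(=O)OC)ccc1OCOC
F2 | step 12 | rac-3-[3,5-bis(methoxymethoxy)-4-(3-methylbut-2-en-1-yl)phenoxy]-2-{3-[(2E)-3,7-dimethylocta-2,6-dien-1-yl]-4-(methoxymethoxy)phenyl}propanoic acid | CC(C)=CCC/C(C)=C/Cc1cc(C(COc2cc(OCOC)c(CC=C(C)C)c(OCOC)c2)C(=O)O)ccc1OCOC
F3 | step 13 | (3S)-3-{3-[(2E)-3,7-dimethylocta-2,6-dien-1-yl]-4-(methoxymethoxy)phenyl}-5,7-bis(methoxymethoxy)-6-(3-methylbut-2-en-1-yl)chroman-4-one | CC(C)=CCC/C(C)=C/Cc1cc([C@H]2COc3cc(OCOC)c(CC=C(C)C)c(OCOC)c3C2=O)ccc1OCOC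
F4 | step 15 | rac-3-{3-[(2E)-3,7-dimethylocta-2,6-dien-1-yl]-4-hydroxyphenyl}-5,7-dihydroxy-6-(3-methylbut-2-en-1-yl)chroman-4-one | CC(C)=CCC/C(C)=C/Cc1cc(C2COc3cc(O)c(CC=C(C)C)c(O)c3C2=O)ccc1O
F5 | step 15 | rac-5,7-bis(tert-butyldimethylsilyloxy)-3-{4-(tert-butyldimethylsilyloxy)-3-[(2E)-3,7-dimethylocta-2,6-dien-1-yl]phenyl}-6-(3-methylbut-2-en-1-yl)chroman-4-one | CC(C)=CCC/C(C)=C/Cc1cc(C2COc3cc(O[Si](C)(C)C(C)(C)C)c(CC=C(C)C)c(O[Si](C)(C)C(C)(C)C)c3C2=O)ccc1O[Si](C)(C)C(C)(C)C
F6 | step 15 | (3R,4R)-5,7-bis(tert-butyldimethylsilyloxy)-3-{4-(tert-butyldimethylsilyloxy)-3-[(2E)-3,7-dimethylocta-2,6-dien-1-yl]phenyl}-6-(3-methylbut-2-en-1-yl)chroman-4-ol | CC(C)=CCC/C(C)=C/Cc1cc([C@@H]2COc3cc(O[Si](C)(C)C(C)(C)C)c(CC=C(C)C)c(O[Si](C)(C)C(C)(C)C)c3[C@@H]2O)ccc1O[Si](C)(C)C(C)(C)C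
F7 | step 15 | (3R)-5,7-bis(tert-butyldimethylsilyloxy)-3-{4-(tert-butyldimethylsilyloxy)-3-[(2E)-3,7-dimethylocta-2,6-dien-1-yl]phenyl}-6-(3-methylbut-2-en-1-yl)chroman-4-one | CC(C)=CCC/C(C)=C/Cc1cc([C@@H]2COc3cc(O[Si](C)(C)C(C)(C)C)c(CC=C(C)C)c(O[Si](C)(C)C(C)(C)C)c3C2=O)ccc1O[Si](C)(C)C(C)(C)C
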